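The constants of this chemistry can't be read singly from these runs, but they show which concentration the rate follows: at 4.00 h, Saturday's flask reads 19.6 % and Monday's 17.1 %, though Monday's holds 5.75 times the Sub.

| flask | Sub | Rgt | remark | time |
|---|---|---|---|---|
| Saturday's | 4 mM | 26 mM | run made earlier |  |
| Tuesday's | 10 mM | 26 mM | run made earlier |  |
| Monday's | 23 mM | 26 mM | run made earlier |  |
| Sunday's | 20 mM | 15 mM | run made earlier |  |
| beta | 5.0 mM | 6.00 mM |  | 60 h |
| alpha | 20 mM | 26.0 mM |  | 30 h |

| run | time / h | Tgt2 / % |
|---|---|---|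
| Saturday's | 4.00 | 19.6 |
| Saturday's | 8.00 | 33.0 |
| Saturday's | 12.0 | 40.4 |
| Saturday's | 15.0 | 46.1 |
| Tuesday's | 1.33 | 5.3 |
| Tuesday's | 3.00 | 12.3 |
| Tuesday's | 6.00 | 25.5 |
| Tuesday's | 15.0 | 43.3 |
| Monday's | 4.00 | 17.1 |
| Monday's | 8.00 | 29.4 |
| Monday's | 12.0 | 35.2 |
| Monday's | 15.0 | 37.8 |
| Sunday's | 2.00 | 5.6 |
| Sunday's | 5.00 | 15.3 |
| Sunday's | 10.0 | 25.5 |
| Sunday's | 15.0 | 30.0 |

(each reading ± 0.5 percentage points)

* the flask that ends with the higher amount of Tgt2, in percent of the Sub charged, or "neither" when 2 percentage points or less lies between them (beta / alpha / neither)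
* final Tgt2, as a percentage of the Sub charged, in beta
* final Tgt2, as a percentage of the Sub charged, in alpha



Two chemists argue over these flasks. The first counts equivalents of Rgt per Sub: 1.20 in beta, 1.30 in alpha. Monday's flask, at 1.13, gains 2.6 percentage points in its last interval, so she expects a plateau set by that ratio, and the answer neither.

The second treats Sub as pseudo-first-order, with a constant proportional to [Rgt]. He multiplies charged [Rgt] by time and expresses the product as hours at 26 mM of Rgt, the Rgt dose: 13.8 h in beta, 30.0 h in alpha, twice as much. Tuesday's flask at 6.00 h and Sunday's at 10.0 h have doses of 6.00 h and 5.77 h, and they read 25.5 % and 25.5 %, with different Sub.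

The dose isn't the whole story: at the same dose of 15.0 h, Saturday's reads 46.1 % and Monday's 37.8 %. My own reckoning uses that pair as a bracket. At beta's dose, Monday's readings give 36.8 % and Saturday's 43.9 %. Continuing Monday's last slope to alpha's dose gives 50.8 %, a figure above that bracket. That slope is falling, so I expect alpha somewhat lower, but still ahead of beta.

The forecast says alpha, with beta at 38 % and alpha at 48 %, and calls alpha “near the maximum”.

Beta ends at 40.6 % and alpha at 46.0 %, so alpha leads by 5.4 points, beyond the margin of 2 points: of these two flasks, the one with the larger dose ends higher.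

    Sub.Rgt → Tgt2 (k = 0.00470 min⁻¹)
    2 Rgt → Tgt (k = 0.180 L mol⁻¹ min⁻¹)
    Sub + Rgt ⇌ Sub.Rgt (K = 71.0 L mol⁻¹, k = 0.190 L mol⁻¹ min⁻¹)

Equivalents have their region where doses are equal: a neighbour of beta, charged with 12 mM of Sub, has the same dose of 13.8 h but 0.500 equiv of Rgt, and it ends at 29.4 %, below beta, with Rgt, its limiting reagent, at 0.97 % of its charge. In beta at 7.57 h, Sub.Rgt has a half-life of 2.5 h by conversion to Tgt2, shorter than the 15 h of Rgt by forward binding alone. At 60.0 h, beta holds 0.485 % of its Sub as Sub.Rgt and 58.9 % as free Sub.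

Readings and results were generated by integration for substances that don't exist, noise included.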